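**Retrosynthetic overview**
- The target, 3,3',4,4',5,5'-hexabromo-1H,1'H-2,2'-bipyrrole, is traced back to 3,3'-dibromo-1H,1'H-2,2'-bipyrrole by electrophilic bromination of the four open positions C4, C5, C4' and C5'.
- The strategy rests on C3 and C3', the carbons of rings A and B next to the inter-ring C2–C2' bond. In 2,2'-bi-1-pyrroline they are the alpha-carbons of the two C=N bonds, so alpha,alpha-dibromination followed by loss of HBr forms both C3–Br bonds and aromatizes both rings.
- 2,2'-Bi-1-pyrroline is traced back to 1,8-diaminooctane-4,5-dione, and that to diethyl oxalate and two molecules of N-vinylpyrrolidin-2-one (double Claisen acylation, then hydrolysis and decarboxylation).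
- Ring order: rings A and B close together as cyclic imines in step 2 and are aromatized together in step 3.

Key step: step 3

Remark: compound 3 is written in its tetraketo form; it should exist largely as enol tautomers, and its two stereocentres are left uncontrolled because step 2 destroys both.

**Step 1**
Reactants: 1 N-vinylpyrrolidin-2-one (two molecules enter the product; 2.3 equiv), 2 diethyl oxalate (1.0 equiv)
Product: 3 1,2-bis(2-oxo-1-vinylpyrrolidin-3-yl)ethane-1,2-dione
Conditions: NaH (4.5 equiv), THF, reflux, slow addition of 2; then aq HCl, 0 °C
Reagents that add atoms: none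
Why: Crossed double Claisen condensation, in which the sodium enolate of lactam 1 acylates each ester carbonyl of the non-enolizable oxalate in turn and deprotonation of each new beta-dicarbonyl unit drives both acylations forward, as in the preparation of 1,3,4,6-tetracarbonyl compounds from dialkyl oxalates.

**Step 2**
Reactants: 3 1,2-bis(2-oxo-1-vinylpyrrolidin-3-yl)ethane-1,2-dione
Product: 5 2,2'-bi-1-pyrroline, via 1,8-diaminooctane-4,5-dione dihydrochloride 4 (not isolated)
Conditions: 6 M HCl, reflux (acetaldehyde distilled off); then NaOH aq, 0 °C, pH 11, CH2Cl2 extraction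
Reagents that add atoms: none
Why: Hot acid should cleave both N-vinyl groups as acetaldehyde, open both beta-keto lactams and decarboxylate the resulting beta-keto acids to the bis(gamma-amino ketone) salt, and on basification each amine should condense with the carbonyl four atoms away in a 5-exo-trig closure to a cyclic imine, which is the classical synthesis of 2-substituted 1-pyrrolines from N-vinylpyrrolidinone.

**Step 3**
Reactants: 5 2,2'-bi-1-pyrroline, 6 N-bromosuccinimide
Product: 9 3,3'-dibromo-1H,1'H-2,2'-bipyrrole, via 3,3,3',3'-tetrabromo-2,2'-bi-1-pyrroline 7 (not isolated), via 4,4'-dibromo-2H,2'H-5,5'-bipyrrole 8 (not isolated)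
Conditions: NBS (4.2 equiv), dry CH2Cl2, 0 °C to rt, dark; filter, concentrate; then NaOMe (6 equiv), MeOH, reflux
Reagents that add atoms: N-bromosuccinimide (6), O=C1CCC(=O)N1Br
Why: Each C=N of 5 equilibrates with its enamine tautomer, whose carbon C3 attacks the bromine of NBS, and a second cycle at the more acidic alpha-bromo imine gives the geminal dibromide, so four equivalents should lead to 7. Methoxide then removes a C4 proton with loss of one bromide from C3 in each ring to give the 2H-pyrrole 8, and deprotonation of its C5 methylene gives the aromatic pyrrolide, which is protonated on nitrogen at work-up to 9. The closest known reaction type is the alpha,alpha-dihalogenation of 2-substituted 1-pyrrolines with N-halosuccinimides followed by alkoxide-induced dehydrohalogenation to 2-substituted 3-halopyrroles. No ring closes and no stereocentre is formed; the step makes the C3–Br and C3'–Br bonds and turns rings A and B into pyrroles, with bromine acting both as oxidant and as substituent. The step needs halogenation at C3 and C3' and not at the nitrogen-bound C5 and C5' methylenes; only C3 is alpha to the imine carbon and can become the enamine carbon, and exclusion of light and radical initiators suppresses hydrogen abstraction at C5. Elimination should prevail over substitution because the CBr2 carbon is fully substituted, and the bromine that remains is vinylic in 8 and is not displaced.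

**Step 4**
Reactants: 9 3,3'-dibromo-1H,1'H-2,2'-bipyrrole, 6 N-bromosuccinimide
Product: 10 3,3',4,4',5,5'-hexabromo-1H,1'H-2,2'-bipyrrole
Conditions: NBS (4.2 equiv), THF, −78 °C to rt, dark; aq Na2S2O3/NaHCO3 work-up
Reagents that add atoms: N-bromosuccinimide (6), O=C1CCC(=O)N1Br
Why: Electrophilic aromatic substitution, in which the electron-rich pyrrole rings should take up bromine first at the free alpha positions C5 and C5' and then at C4 and C4', since pyrroles are brominated exhaustively by NBS even when already halogenated.

**Compound list**
1 | N-vinylpyrrolidin-2-one (1-ethenylpyrrolidin-2-one) | C=CN1CCCC1=O | starting material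
2 | diethyl oxalate | CCOC(=O)C(=O)OCC | starting material
3 | 1,2-bis(2-oxo-1-vinylpyrrolidin-3-yl)ethane-1,2-dione (mixture of stereoisomers and enol tautomers) | C=CN1CCC(C1=O)C(=O)C(=O)C1CCN(C=C)C1=O | intermediate
4 | 1,8-diaminooctane-4,5-dione dihydrochloride | NCCCC(=O)C(=O)CCCN.Cl.Cl | intermediate
5 | 2,2'-bi-1-pyrroline (3,3',4,4'-tetrahydro-2H,2'H-5,5'-bipyrrole) | C1CN=C(C1)C1=NCCC1 | intermediate
6 | N-bromosuccinimide | O=C1CCC(=O)N1Br | starting material
7 | 3,3,3',3'-tetrabromo-2,2'-bi-1-pyrroline (4,4,4',4'-tetrabromo-3,3',4,4'-tetrahydro-2H,2'H-5,5'-bipyrrole) | BrC1(Br)CCN=C1C1=NCCC1(Br)Br | intermediate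
8 | 4,4'-dibromo-2H,2'H-5,5'-bipyrrole | BrC1=CCN=C1C1=NCC=C1Br | intermediate
9 | 3,3'-dibromo-1H,1'H-2,2'-bipyrrole | Brc1cc[nH]c1-c1[nH]ccc1Br | intermediate
10 | 3,3',4,4',5,5'-hexabromo-1H,1'H-2,2'-bipyrrole | Brc1[nH]c(-c2[nH]c(Br)c(Br)c2Br)c(Br)c1Br | target

**Total step count:** 4
**Longest linear sequence:** 4 steps (1 → 3 → 5 → 9 → 10)

**Steps most likely to fail**

Step 3. Methoxide may add to the C=N bond of the alpha,alpha-dibromo imine or take up electrophilic bromine, so that bromine is lost reductively. The two rings may also be brominated unevenly, which leaves one ring that cannot aromatize. The fallback sets out from 5 and comes back at 10. Compound 5 is dehydrogenated over 10% Pd/C in refluxing mesitylene under nitrogen to 1H,1'H-2,2'-bipyrrole F1. F1 is then brominated at all six ring carbons with six equivalents of 6 in THF from −78 °C to rt to give 10. This gives up the bromination-driven aromatization and leaves the hindered C3 and C3' positions to the final substitution.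

Step 2. Each amine may close onto the distal carbonyl to form six-membered rings instead of the pyrrolines. In addition, retro-Claisen cleavage in hot acid or self-condensation of the alpha-diketone when the amines are set free may consume the material. The fallback sets out from 1 and comes back at 5, and it forms the inter-ring bond after the rings exist, so ring size is no longer in question. Dilute aqueous HCl at rt cleaves the N-vinyl group of 1 to pyrrolidin-2-one F2. Boc2O with catalytic 4-(dimethylamino)pyridine in MeCN gives tert-butyl 2-oxopyrrolidine-1-carboxylate F3. KN(SiMe3)2 and diphenyl chlorophosphate in THF at −78 °C give the enol phosphate tert-butyl 5-[(diphenoxyphosphoryl)oxy]-2,3-dihydro-1H-pyrrole-1-carboxylate F4. A one-pot borylation and Suzuki homocoupling (bis(pinacolato)diboron 0.5 equiv, PdCl2(PPh3)2, K3PO4, dioxane, 80 °C) joins two molecules at C2 to di-tert-butyl 4,4',5,5'-tetrahydro-1H,1'H-[2,2'-bipyrrole]-1,1'-dicarboxylate F5. Trifluoroacetic acid in CH2Cl2, followed by basic work-up, removes both Boc groups, and the freed enamines tautomerize to the bis-imine 5.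

Step 1. The condensation may stall after the first acylation, because the remaining ester is then conjugated with an enolate and is a poor electrophile. The fallback sets out from 1 and comes back at 3. Compound 1 is converted to its lithium enolate with LiN(iPr)2 in THF at −78 °C and treated with N,N'-dimethoxy-N,N'-dimethyloxamide (0.45 equiv). Both additions then pass through chelated tetrahedral intermediates that do not collapse to an enolizable ketone until the acidic quench, which should give 3. No compound outside the compound list is formed (F0).

**Further compounds**
F1 | step 3 | 1H,1'H-2,2'-bipyrrole | c1c[nH]c(c1)-c1ccc[nH]1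
F2 | step 2 | pyrrolidin-2-one | O=C1CCCN1
F3 | step 2 | tert-butyl 2-oxopyrrolidine-1-carboxylate | CC(C)(C)OC(=O)N1CCCC1=O
F4 | step 2 | tert-butyl 5-[(diphenoxyphosphoryl)oxy]-2,3-dihydro-1H-pyrrole-1-carboxylate | CC(C)(C)OC(=O)N1CCC=C1OP(=O)(Oc1ccccc1)Oc1ccccc1
F5 | step 2 | di-tert-butyl 4,4',5,5'-tetrahydro-1H,1'H-[2,2'-bipyrrole]-1,1'-dicarboxylate | CC(C)(C)OC(=O)N1CCC=C1C1=CCCN1C(=O)OC(C)(C)C
F0 | step 1 | none | none
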